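**Plan**

1. Ring numbering used throughout: C1 (heptenyl), C2 and C6 (each bearing a carboxyl carbon), C3 (pentyl), C4=C5. The retrosynthesis cuts the two amide C–N bonds first (diester 11), then traces the C3–H/C4=C5 array back to the enone C3=C4–C5=O of 7 by a reductive 1,3-transposition, then cuts the ring of 7 at C1–C2, C1–C6 and C3–C4.
2. Enabling feature: C1 with its alkenyl arm lies between two carboxyl-bearing carbons, and C3 and C5 are ketone carbons in 7. C1 is therefore the aldehyde carbon of (E)-oct-2-enal, C2/C3 the α- and keto carbons of methyl 3-oxooctanoate, and C6/C5/C4 the α-, keto and methyl carbons of methyl acetoacetate.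
3. Forward: the only ring is made in step 1 (Knoevenagel condensation, Michael addition and aldol condensation in one flask). Step 2 gives the tosylhydrazone, step 3 reduces it with migration of the double bond, step 4 converts both esters into isobutylamides.
4. Stereochemistry: C1 comes from the thiourea-controlled Michael addition; C2 and C6 settle by equilibration trans to the heptenyl group; C3 is set by suprafacial hydrogen transfer from a C5 diazene whose configuration follows from axial hydride delivery; the E double bond is carried in with oct-2-enal.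

Key step: step 1

Assumption: the sense of induction of the amine–thiourea on acceptor 4 cannot be predicted with confidence; the catalyst enantiomer is to be chosen once a trial run has established the sense at C1.

**Step 1**
Reactants: 1 (E)-oct-2-enal; 2 methyl 3-oxooctanoate; 3 methyl acetoacetate
Product: 7 dimethyl (1R,2S,3S)-2-[(E)-hept-1-enyl]-6-oxo-4-pentylcyclohex-4-ene-1,3-dicarboxylate, via Knoevenagel dienoate 4 (not isolated), via acyclic Michael adduct 5 (not isolated), via cyclic ketol 6 (not isolated)
Conditions: a) 1 (1.1 equiv), 2 (1.0 equiv), piperidine/AcOH (5 mol % each), 4 Å MS, CH2Cl2, 0 °C, then short silica pad and solvent exchange to toluene; b) 3 (1.2 equiv), 1-[3,5-bis(trifluoromethyl)phenyl]-3-[trans-2-(dimethylamino)cyclohexyl]thiourea (10 mol %, the enantiomer that delivers (3R)-5), toluene, −20 °C; c) piperidine/AcOH (20 mol % each), 0 °C to rt; d) p-TsOH·H2O (0.6 equiv), 50 °C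
Reagents that add atoms: none
Why: Proposed new method: the crossed, enantioselective three-component version on a dienylidene acceptor is not documented, but it rests on two known reaction types, the Hagemann–Knoevenagel cyclohexenone synthesis from an aldehyde and two β-keto esters and the tertiary amine–thiourea-catalysed Michael addition of β-keto esters to alkylidene 1,3-dicarbonyl compounds, and each mechanistic event is ordinary. Iminium-mediated Knoevenagel condensation of 1 with 2 gives 4 (C1–C2), the thiourea then holds the 1,3-dicarbonyl unit of 4 by hydrogen bonding while its dimethylamino group delivers the enol of 3 to the former aldehyde carbon (C1–C6), piperidine next converts the less hindered acetyl ketone of 5 into an enamine that adds to the octanoyl ketone (C3–C4), and acid dehydrates ketol 6 into conjugation. The ring closes by a 6-(enolendo)-exo-trig aldol addition, favoured by the Baldwin rules. C1 is fixed by the catalyst, which exposes one face of the acceptor, and cannot epimerise once the ring is closed, whereas C2 and C6 stay enolisable (retro-aldol at the ketol stage, β-keto ester and vinylogous enolisation in 7) and settle equatorial, both trans to the heptenyl group. The step needs 1,4- instead of 1,6-addition, a crossed assembly, and closure through the acetyl methyl instead of the octanoyl α'-methylene; the first is secured by the two carbonyl groups that activate the former aldehyde carbon and by the fact that only the 1,4-adduct can cyclise, the second by adding 3 only after 2 is consumed, and the third by the lower steric demand of the methyl ketone in enamine formation and of ketol 6, which has one ring substituent fewer than its regioisomer.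

**Step 2**
Reactants: 7 dimethyl (1R,2S,3S)-2-[(E)-hept-1-enyl]-6-oxo-4-pentylcyclohex-4-ene-1,3-dicarboxylate
Product: 8 dimethyl (1R,2S,3S)-2-[(E)-hept-1-enyl]-6-[2-(4-methylbenzenesulfonyl)hydrazinylidene]-4-pentylcyclohex-4-ene-1,3-dicarboxylate
Conditions: TsNHNH2 (1.1 equiv), AcOH (5 mol %), MeOH, rt
Reagents that add atoms: 4-methylbenzenesulfonohydrazide, SMILES Cc1ccc(cc1)S(=O)(=O)NN
Why: Acid-catalysed hydrazone condensation at the only ketone: the ester carbonyls do not react, the fully substituted enone terminus C3 resists aza-Michael addition, and C6, still enolisable beside the C=N bond, should remain equatorial and trans to the heptenyl group.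

**Step 3**
Reactants: 8 dimethyl (1R,2S,3S)-2-[(E)-hept-1-enyl]-6-[2-(4-methylbenzenesulfonyl)hydrazinylidene]-4-pentylcyclohex-4-ene-1,3-dicarboxylate
Product: 11 dimethyl (1R,2R,3S,6R)-2-[(E)-hept-1-enyl]-6-pentylcyclohex-4-ene-1,3-dicarboxylate, via N-boryl sulfonylhydrazine 9 (not isolated), via allylic diazene 10 (not isolated)
Conditions: catecholborane (2.5 equiv), CHCl3, 0 °C; then NaOAc·3H2O (3 equiv), reflux
Reagents that add atoms: none
Why: This is the catecholborane reduction of an α,β-unsaturated tosylhydrazone with 1,3-transposition of the alkene: hydride should add to C5 axially, anti to the axial C6–H and thus on the face of the two ester groups, sulfinate loss then leaves the C5 diazene on the heptenyl face, and its retro-ene loss of N2 delivers hydrogen suprafacially to that face of C3, which places the pentyl group cis to the C2 ester and moves the double bond to C4=C5.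

**Step 4**
Reactants: 11 dimethyl (1R,2R,3S,6R)-2-[(E)-hept-1-enyl]-6-pentylcyclohex-4-ene-1,3-dicarboxylate; 12 isobutylamine (2-methylpropan-1-amine)
Product: 13 (1R,2R,3S,6R)-2-[(E)-hept-1-enyl]-N1,N3-bis(2-methylpropyl)-6-pentylcyclohex-4-ene-1,3-dicarboxamide
Conditions: 12 (6 equiv), AlMe3 (6 equiv), toluene, 0 °C then 80 °C; aqueous potassium sodium tartrate work-up
Reagents that add atoms: none
Why: Trimethylaluminium-mediated aminolysis of esters, in which the dimethylaluminium amide formed from 12 and AlMe3 converts both methyl esters into secondary amides under Lewis-acidic, weakly basic conditions that should leave the four ring stereocentres and the position of the ring double bond untouched, no new stereocentre being formed.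

**Compound list**

1 | (E)-oct-2-enal | CCCCC/C=C/C=O | starting material
2 | methyl 3-oxooctanoate | CCCCCC(=O)CC(=O)OC | starting material
3 | methyl acetoacetate (methyl 3-oxobutanoate) | CC(=O)CC(=O)OC | starting material
4 | methyl (4E)-2-hexanoyldeca-2,4-dienoate (E/Z mixture at C2=C3) | CCCCC/C=C/C=C(C(=O)CCCCC)C(=O)OC | intermediate
5 | dimethyl (3R)-2-acetyl-3-[(E)-hept-1-enyl]-4-hexanoylpentanedioate (epimers at C2 and C4) | CCCCC/C=C/[C@@H](C(C(=O)CCCCC)C(=O)OC)C(C(C)=O)C(=O)OC | intermediate
6 | dimethyl (1R,2S,3S)-2-[(E)-hept-1-enyl]-4-hydroxy-6-oxo-4-pentylcyclohexane-1,3-dicarboxylate (carbinol configuration at C4 left open) | CCCCC/C=C/[C@H]1[C@H](C(=O)OC)C(O)(CCCCC)CC(=O)[C@@H]1C(=O)OC | intermediate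
7 | dimethyl (1R,2S,3S)-2-[(E)-hept-1-enyl]-6-oxo-4-pentylcyclohex-4-ene-1,3-dicarboxylate | CCCCC/C=C/[C@H]1[C@H](C(=O)OC)C(CCCCC)=CC(=O)[C@@H]1C(=O)OC | intermediate
8 | dimethyl (1R,2S,3S)-2-[(E)-hept-1-enyl]-6-[2-(4-methylbenzenesulfonyl)hydrazinylidene]-4-pentylcyclohex-4-ene-1,3-dicarboxylate | CCCCC/C=C/[C@H]1[C@H](C(=O)OC)C(CCCCC)=CC(=NNS(=O)(=O)c2ccc(C)cc2)[C@@H]1C(=O)OC | intermediate
9 | dimethyl (1R,2S,3S,6R)-6-[1-(1,3,2-benzodioxaborol-2-yl)-2-(4-methylbenzenesulfonyl)hydrazinyl]-2-[(E)-hept-1-enyl]-4-pentylcyclohex-4-ene-1,3-dicarboxylate | CCCCC/C=C/[C@H]1[C@H](C(=O)OC)C(CCCCC)=C[C@@H](N(B2Oc3ccccc3O2)NS(=O)(=O)c2ccc(C)cc2)[C@@H]1C(=O)OC | intermediate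
10 | dimethyl (1R,2S,3S,6R)-6-diazenyl-2-[(E)-hept-1-enyl]-4-pentylcyclohex-4-ene-1,3-dicarboxylate | CCCCC/C=C/[C@H]1[C@H](C(=O)OC)C(CCCCC)=C[C@@H](N=N)[C@@H]1C(=O)OC | intermediate
11 | dimethyl (1R,2R,3S,6R)-2-[(E)-hept-1-enyl]-6-pentylcyclohex-4-ene-1,3-dicarboxylate | CCCCC/C=C/[C@H]1[C@H](C(=O)OC)[C@H](CCCCC)C=C[C@@H]1C(=O)OC | intermediate
12 | isobutylamine (2-methylpropan-1-amine) | CC(C)CN | starting material
13 | (1R,2R,3S,6R)-2-[(E)-hept-1-enyl]-N1,N3-bis(2-methylpropyl)-6-pentylcyclohex-4-ene-1,3-dicarboxamide | CCCCC/C=C/[C@H]1[C@H](C(=O)NCC(C)C)[C@H](CCCCC)C=C[C@@H]1C(=O)NCC(C)C | target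

**Step count and risks**

Total: 4 steps. Longest linear sequence: 4 steps (1, 2 and 3 to 13).

Step 1 (riskiest). The ring may close through the wrong enamine (octanoyl α'-methylene onto the acetyl carbonyl), and amine-induced retro-Michael exchange of the two keto ester arms during the ketol stage would blur both the constitution and the configuration at C1. The E/Z mobility of acceptor 4 may also limit facial control. The fallback is the known Michael addition/intramolecular Horner–Wadsworth–Emmons annulation, in which the nucleophilic carbon is marked by a phosphonate so that closure is an irreversible olefination needing no secondary amine. It sets out from 1 and 2, which are condensed with TiCl4/pyridine (THF, 0 °C), and 4 is isolated. The known reagent methyl 4-(diethoxyphosphoryl)-3-oxobutanoate F1 is added through its C2 to 4 under the same thiourea, taken in the enantiomeric series that gives dimethyl (3S)-2-[2-(diethoxyphosphoryl)acetyl]-3-[(E)-hept-1-enyl]-4-hexanoylpentanedioate F2. LiCl/DBU in MeCN then closes C3=C4 onto the octanoyl ketone, which brings the sequence back to the route at 7.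

Step 3. Hydride may reach the hydrazone carbon from the equatorial direction or with little facial preference; because the hydrogen shift is suprafacial, this would appear as the wrong or a mixed configuration at C3. Enehydrazine tautomerism of the β-keto ester hydrazone may also slow the reduction. The fallback reaches the same diazene from an allylic alcohol whose configuration is chosen by the reducing agent and can be purified before the transposition. It sets out from 7: chelation-controlled 1,2-reduction with Zn(BH4)2 (Et2O, −20 °C) should give the cis-β-hydroxy ester dimethyl (1R,2S,3S,6S)-2-[(E)-hept-1-enyl]-6-hydroxy-4-pentylcyclohex-4-ene-1,3-dicarboxylate F3. Mitsunobu displacement with 2-nitrobenzenesulfonohydrazide (PPh3, diethyl azodicarboxylate, THF, −30 °C) inverts C5 and gives dimethyl (1R,2S,3S,6R)-2-[(E)-hept-1-enyl]-6-[1-(2-nitrobenzenesulfonyl)hydrazinyl]-4-pentylcyclohex-4-ene-1,3-dicarboxylate F4. On warming, this loses the sulfinic acid and joins the route at diazene 10, which goes on to 11.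

Step 4. The aluminium amide or the excess amine may shift the C4=C5 double bond into conjugation with the C6 carbonyl by deprotonation at C6, or the hindered C2 ester may resist aminolysis. The fallback goes through the free acid. It sets out from 11: both methyl esters are cleaved with Me3SnOH (1,2-dichloroethane, 80 °C) to (1R,2R,3S,6R)-2-[(E)-hept-1-enyl]-6-pentylcyclohex-4-ene-1,3-dicarboxylic acid F5, which is coupled with 12 (EDC·HCl, HOBt, CH2Cl2, 0 °C to rt) to arrive at 13.

**Further compounds**

F1 | step 1 | methyl 4-(diethoxyphosphoryl)-3-oxobutanoate | CCOP(=O)(OCC)CC(=O)CC(=O)OC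
F2 | step 1 | dimethyl (3S)-2-[2-(diethoxyphosphoryl)acetyl]-3-[(E)-hept-1-enyl]-4-hexanoylpentanedioate | CCCCC/C=C/[C@@H](C(C(=O)CCCCC)C(=O)OC)C(C(=O)CP(=O)(OCC)OCC)C(=O)OC
F3 | step 3 | dimethyl (1R,2S,3S,6S)-2-[(E)-hept-1-enyl]-6-hydroxy-4-pentylcyclohex-4-ene-1,3-dicarboxylate | CCCCC/C=C/[C@H]1[C@H](C(=O)OC)C(CCCCC)=C[C@H](O)[C@@H]1C(=O)OC
F4 | step 3 | dimethyl (1R,2S,3S,6R)-2-[(E)-hept-1-enyl]-6-[1-(2-nitrobenzenesulfonyl)hydrazinyl]-4-pentylcyclohex-4-ene-1,3-dicarboxylate | CCCCC/C=C/[C@H]1[C@H](C(=O)OC)C(CCCCC)=C[C@@H](N(N)S(=O)(=O)c2ccccc2[N+](=O)[O-])[C@@H]1C(=O)OC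
F5 | step 4 | (1R,2R,3S,6R)-2-[(E)-hept-1-enyl]-6-pentylcyclohex-4-ene-1,3-dicarboxylic acid | CCCCC/C=C/[C@H]1[C@H](C(=O)O)[C@H](CCCCC)C=C[C@@H]1C(=O)O
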